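## Analysis of the target

The target 14 is a 2,3-dihydro-1,4-benzodioxine: a benzene ring (ring A) fused to a six-membered dioxane ring. It carries a 3,4,5-trimethoxyphenyl group (ring B) on C3, a hydroxymethyl group on C2, an (E)-propenal chain on C6 and a free phenol on C8. The two stereocentres, C2 and C3, are both S, are adjacent, each bear one ring oxygen, and hold their substituents trans (both equatorial in the half-chair). The sensitive groups are the enal (a Michael acceptor that does not tolerate hydrides, strong nucleophiles or strong base), the electron-rich free phenol, and the C3–O4 bond, a benzylic aryl ether that can ionise in strong acid and is cleaved by hydrogenolysis. The hard part is ring A: C4a, C8a and C8 carry three adjacent oxygens that are all different (O4 bound to C3, O1 bound to C2, one free hydroxyl). A route from a pyrogallol-type arene must therefore tell three neighbouring phenols apart, and oxidative coupling of a catechol with a cinnamyl alcohol gives neither regiocontrol nor a single enantiomer. The plan rests on the fact that O1 and the C8 hydroxyl sit on neighbouring carbons next to C4a. With O4 in place and a halogen on C8, the C8a–C8 pair can be unmasked as an aryne; the C2 oxygen adds to C8a and the carbanion left on C8 is converted into the hydroxyl. Ring A then starts as a 1,3,5-trisubstituted benzene with a single oxygen, and both stereocentres are set in an open chain before the ring is closed.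

## Retrosynthetic reasoning

**14 to 13.** The C=C bond of the enal is cut first, leading back to aldehyde 13. The enal is the most fragile group, so it is made last, under neutral conditions, by a stabilised two-carbon phosphorus ylide that gives the E alkene and tolerates the free phenol and the primary alcohol.

**13 to 12.** No skeletal bond is cut here. The C6 aldehyde is masked as a dioxolane and the primary alcohol as a methoxymethyl ether in 12. Both groups withstand lithium amides, alkoxides, borates and alkaline peroxide, and both fall in one aqueous acid treatment, so the strong-acid step is done before the enal exists.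

**12 to 8 (key disconnection).** The bonds O1–C8a and C8–O are cut together, which leads to the syn bromo ether alcohol 8. Cutting here, and not at O4–C4a or at a C–O bond of a stereocentre, leaves both stereocentres in an acyclic chain where they can be set by well-understood reactions, and removes two of the three ring A oxygens at once. In the forward direction a hindered lithium amide removes the proton between O4 and bromine and lithium bromide is lost to give aryne 9. The tethered alkoxide closes the ring to aryllithium 10, which is borylated to 11 and oxidised to phenol 12.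

**8 to 6 via 7.** Alcohol 8 has the aryloxy and hydroxyl groups syn, whereas the dependable route to such aryloxy alcohols, opening of a trans epoxide, gives the anti isomer 6. The carbinol carbon is therefore inverted: Mitsunobu esterification to 7, then methanolysis to 8.

**6 to 5 to 4 and 2.** The benzylic O4–C3 bond is cut. Phenol 2 opens epoxy alcohol 4 at the benzylic carbon with inversion to give anti diol 5, whose primary hydroxyl is then masked to give 6. This joins the ring A and ring B halves convergently and stereospecifically.

**4 to 3, and 2 to 1.** Epoxy alcohol 4 comes from allylic alcohol 3 by catalytic asymmetric epoxidation, which sets both stereocentres. Phenol 2 is the cyclic acetal of the commercial aldehyde 1.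

## Alternatives that were turned down

**Alternative 1: ring expansion of a benzodioxole by a carbenoid.**
- Disconnection: O1–C2 and C2–C3 are cut together. The dioxane is seen as an expanded 2-aryl-1,3-benzodioxole whose C8 oxygen carries a diazoacetate (A2); this supplies C2 and the future CH2OH carbon.
- Forward key step: a carbenoid generated with Rh2(OAc)4 is captured by the dioxole oxygen on C8a to give an oxonium ylide. A 1,2-shift of the acetal carbon to the carbene carbon gives tricyclic lactone A1. Hydride reduction and benzylic oxidation would then lead to 13.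
- For: ring A comes from a gallate ester with all three oxygens present and no need to differentiate them. The C2–C3 bond is made in the key step. The route to 14 is about six operations, shorter than the chosen one.
- Against: C2 and C3 are both created in the shift. The migrating carbon is benzylic and oxygen-stabilised, so the shift passes through a radical or ion pair in which it is planar. The configuration of the acetal carbon of A2 is lost, and the metal need not be bound when the bond forms. Neither the absolute configuration nor the trans relationship has a reliable source, so a single enantiomer would need a resolution. The carbenoid can also attack the electron-rich ring B.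
- Comparison: this alternative is stronger on step count and on the ring A oxygenation problem. The chosen strategy offers in its place stereocentres from a catalytic asymmetric epoxidation and two SN2 inversions, and a key step that cannot alter them.

**Alternative 2: iodoetherification of a 1-arylallyl aryl ether.**
- Disconnection: O1–C2 is cut, with C2 as the internal carbon of a vinyl group. O4–C3 is made earlier by an iridium-catalysed branched allylic etherification ([Ir(cod)Cl]2 with a chiral phosphoramidite), giving ether A4.
- Forward key step: an electrophilic iodine source activates the vinyl group of A4, and the free phenol on C8a attacks the internal carbon (6-exo) to give iodomethyl benzodioxane A3.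
- For: C3 is set by catalyst control, as good a source of absolute configuration as the epoxidation. Conditions are mild, no strong base is used, and the aldehyde needs no mask.
- Against, ring A: A4 needs the catechol oxygen para to the formyl group free while its meta neighbour is allylated. The para oxygen is the more acidic and would react first, so extra protecting-group steps on three adjacent oxygens are required.
- Against, C2: C2 is set by 1,2-induction in the cyclisation, a kinetic preference rather than a stereospecific event.
- Against, the iodide: CH2I must still be turned into CH2OH. This is a branched primary iodide with two β-oxygens, for which substitution is slow and elimination to an exocyclic enol ether competes. Ring B is also open to iodination.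
- Comparison: equal on C3, weaker on C2 and on ring A, and no shorter once the extra steps are counted. The chosen strategy derives the trans relationship stereospecifically and never has to differentiate catechol oxygens.

**Alternative 3: benzylic C–H oxidation closing the ring at C3.**
- Disconnection: C3–O4 is cut and C3 becomes a benzylic methylene. Ring A is a symmetrical 3,5-dihydroxy-4-alkoxybenzaldehyde ether, A6.
- Forward key step: a high-potential quinone removes hydride from the benzylic methylene of A6, and either flanking phenol traps the cation to give benzodioxane A5.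
- For: it is the shortest route on paper. The symmetry of ring A removes any regiochemical question, C2 comes from an enantiopure three-carbon epoxide, and A5 needs only desilylation and olefination.
- Against: the oxidant meets two free phenols on an electron-rich ring, which are at least as easily oxidised as the methylene. Ring B is a poorer hydride donor than a 4-alkoxybenzyl group, because its central methoxy group is twisted out of conjugation. The cation has a β-hydrogen on C2 and can lose a proton. The C3–H of A5 is benzylic and α to oxygen, so over-oxidation is easier than the first oxidation. The C3 configuration rests on a preference for the trans ring, not on a stereospecific step.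
- Comparison: stronger on step economy. The chosen strategy keeps oxidants away from free phenols and fixes both centres before ring closure.

Key step: step 7

Remark: benzodioxane positions are numbered as in the target throughout (O1, C2 with the CH2O arm, C3 with ring B, O4, C6 with the carbon substituent, C8 with the oxygen); "anti" and "syn" refer to the aryloxy and hydroxyl groups on the zigzag chain; alcohol 3 is taken as a purchased compound.

## Route

Step 1
Reactants: 1 3-bromo-5-hydroxybenzaldehyde
Product: 2 3-bromo-5-(1,3-dioxolan-2-yl)phenol
Conditions: HOCH2CH2OH (3 equiv), p-TsOH·H2O (5 mol%), toluene, reflux, Dean–Stark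
Reagents that add atoms: ethylene glycol OCCO
Why: Acid-catalysed acetalisation driven by azeotropic removal of water; the phenol is inert, and the dioxolane shields the aldehyde from the hydroxide, alkoxide and lithium amide used later.

Step 2
Reactants: 3 (E)-3-(3,4,5-trimethoxyphenyl)prop-2-en-1-ol
Product: 4 [(2R,3R)-3-(3,4,5-trimethoxyphenyl)oxiran-2-yl]methanol
Conditions: Ti(OiPr)4 (10 mol%), D-(−)-diethyl tartrate (12 mol%), t-BuOOH (2 equiv, decane), 4 Å MS, CH2Cl2, −20 °C
Reagents that add atoms: tert-butyl hydroperoxide CC(C)(C)OO
Why: Sharpless asymmetric epoxidation of an (E)-allylic alcohol; the D-(−)-tartrate ligand directs oxygen to the alkene face that gives the (2R,3R)-epoxide, so both stereocentres are set here by the catalyst, and high enantiomeric excess is expected for (E)-cinnamyl alcohols. Catalytic titanium with molecular sieves limits opening of the electron-rich benzylic epoxide.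

Step 3
Reactants: 4 [(2R,3R)-3-(3,4,5-trimethoxyphenyl)oxiran-2-yl]methanol; 2 3-bromo-5-(1,3-dioxolan-2-yl)phenol
Product: 5 (2R,3S)-3-[3-bromo-5-(1,3-dioxolan-2-yl)phenoxy]-3-(3,4,5-trimethoxyphenyl)propane-1,2-diol
Conditions: aq. NaOH (0.5 equiv), H2O/1,4-dioxane, 70 °C
Reagents that add atoms: none
Why: Phenoxide opening of a 3-aryl-2,3-epoxy alcohol; attack should occur at the benzylic carbon, which is activated for SN2, while the other epoxide carbon is retarded by the adjacent CH2OH oxygen. Basic conditions keep the opening SN2, so the benzylic centre is inverted cleanly (R to S) and the anti diol results.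

Step 4
Reactants: 5 (2R,3S)-3-[3-bromo-5-(1,3-dioxolan-2-yl)phenoxy]-3-(3,4,5-trimethoxyphenyl)propane-1,2-diol
Product: 6 (1S,2R)-1-[3-bromo-5-(1,3-dioxolan-2-yl)phenoxy]-3-(methoxymethoxy)-1-(3,4,5-trimethoxyphenyl)propan-2-ol
Conditions: MOMCl (1.1 equiv), iPr2NEt (2 equiv), CH2Cl2, −20 → 0 °C
Reagents that add atoms: chloromethyl methyl ether COCCl
Why: O-alkylation with an α-chloro ether; the primary hydroxyl is far more accessible than the secondary one, which is flanked by a carbon bearing ring B and the aryloxy group. The methoxymethyl ether cannot migrate to the neighbouring alkoxide in step 7.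

Step 5
Reactants: 6 (1S,2R)-1-[3-bromo-5-(1,3-dioxolan-2-yl)phenoxy]-3-(methoxymethoxy)-1-(3,4,5-trimethoxyphenyl)propan-2-ol
Product: 7 (1S,2S)-1-[3-bromo-5-(1,3-dioxolan-2-yl)phenoxy]-3-(methoxymethoxy)-1-(3,4,5-trimethoxyphenyl)propan-2-yl 4-nitrobenzoate
Conditions: PPh3 (2 equiv), DIAD (2 equiv), 4-O2NC6H4CO2H (2 equiv), THF, 0 °C → rt
Reagents that add atoms: 4-nitrobenzoic acid O=C(O)c1ccc(cc1)[N+](=O)[O-]
Why: Mitsunobu reaction; the carboxylate displaces the oxyphosphonium group by SN2, which inverts the carbinol carbon (R to S) and turns the anti into the syn arrangement. The acidic 4-nitrobenzoic acid is the usual choice for hindered secondary alcohols, and the ester may offer a crystallisation point to raise stereochemical purity.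

Step 6
Reactants: 7 (1S,2S)-1-[3-bromo-5-(1,3-dioxolan-2-yl)phenoxy]-3-(methoxymethoxy)-1-(3,4,5-trimethoxyphenyl)propan-2-yl 4-nitrobenzoate
Product: 8 (1S,2S)-1-[3-bromo-5-(1,3-dioxolan-2-yl)phenoxy]-3-(methoxymethoxy)-1-(3,4,5-trimethoxyphenyl)propan-2-ol
Conditions: K2CO3 (0.5 equiv), MeOH, rt
Reagents that add atoms: none
Why: Base-catalysed methanolysis of an activated aryl ester; cleavage is at the acyl carbon, so the carbinol configuration is retained, and the aryl bromide, dioxolane and methoxymethyl ether are inert.

Step 7
Reactants: 8 (1S,2S)-1-[3-bromo-5-(1,3-dioxolan-2-yl)phenoxy]-3-(methoxymethoxy)-1-(3,4,5-trimethoxyphenyl)propan-2-ol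
Product: 12 (2S,3S)-6-(1,3-dioxolan-2-yl)-8-hydroxy-2-[(methoxymethoxy)methyl]-3-(3,4,5-trimethoxyphenyl)-2,3-dihydro-1,4-benzodioxine, via aryne lithium alkoxide 9 (not isolated), via 8-lithio benzodioxane 10 (not isolated), via lithium aryltrimethoxyborate 11 (not isolated)
Conditions: lithium 2,2,6,6-tetramethylpiperidide (2.5 equiv, from the amine and n-butyllithium), THF (0.02 M), −78 → −20 °C; B(OMe)3 (5 equiv), −78 °C → rt; 30% H2O2, aq. NaOH, 0 °C
Reagents that add atoms: hydrogen peroxide OO (the C8 oxygen of 12); trimethyl borate COB(OC)OC (boron and methoxy groups of 11 only); lithium 2,2,6,6-tetramethylpiperidide [Li+].CC1(C)CCCC(C)(C)[N-]1 (lithium of 9, 10 and 11 only)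
Why: The first equivalent of base forms the lithium alkoxide and the second removes C8a–H, the ring proton flanked by O4 and bromine and therefore the most acidic; on warming, this ortho-lithio bromide loses LiBr, its only good ortho leaving group, to give aryne 9 across C8a–C8. The alkoxide oxygen then adds in the ring plane to C8a, a 6-exo-dig closure of the dioxane ring; C8 is out of reach because bonding there would require a meta-bridged seven-membered ring, so the tether overrides the usual preference of nucleophiles for the aryne carbon remote from an alkoxy group. The carbanion appears on C8 as aryllithium 10, ortho to the new O1 and inductively stabilised by it; B(OMe)3 captures it as borate 11, and alkaline H2O2 converts the C–B bond into the C8 hydroxyl of 12 at the same position. The closest known reaction type is the base-induced aryne cyclisation of meta-halophenyl substrates bearing a tethered amide or alkoxide (indoline, dihydrobenzofuran and chroman closures) with electrophilic trapping of the resulting aryllithium; borylation and oxidation of aryllithiums is routine. No stereocentre is formed: both existing centres are carbinol carbons whose C–O bonds are not broken, so syn 8 can only give the trans ring. Three selectivities are needed: lithiation at C8a and not at C7 or C5 (secured by the O/Br flanking and by the alkoxide holding the base nearby; a C5 lithio species has no leaving group and is unproductive but harmless); intramolecular over intermolecular capture of the aryne (high dilution and a hindered amide that is a poor nucleophile and has no β-hydrogen to reduce the aryne); and survival of 10 until the borate arrives (the hindered amine by-product is a slow proton donor and the mixture is re-cooled before the quench).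

Step 8
Reactants: 12 (2S,3S)-6-(1,3-dioxolan-2-yl)-8-hydroxy-2-[(methoxymethoxy)methyl]-3-(3,4,5-trimethoxyphenyl)-2,3-dihydro-1,4-benzodioxine
Product: 13 (2S,3S)-8-hydroxy-2-(hydroxymethyl)-3-(3,4,5-trimethoxyphenyl)-2,3-dihydro-1,4-benzodioxine-6-carbaldehyde
Conditions: 3 M aq. HCl/THF (1:1), 45 °C
Reagents that add atoms: water O
Why: Acid hydrolysis of both acetal-type groups (dioxolane and methoxymethyl ether) in one operation, carried out before the enal exists. The benzylic C3–O4 bond should hold: the central methoxy group of ring B is twisted by its neighbours and the two meta methoxy groups withdraw inductively, so ionisation is much harder than for a 4-methoxybenzyl ether, and any reversible opening would re-close to the favoured trans ring.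

Step 9
Reactants: 13 (2S,3S)-8-hydroxy-2-(hydroxymethyl)-3-(3,4,5-trimethoxyphenyl)-2,3-dihydro-1,4-benzodioxine-6-carbaldehyde
Product: 14 (2E)-3-[(2S,3S)-8-hydroxy-2-(hydroxymethyl)-3-(3,4,5-trimethoxyphenyl)-2,3-dihydro-1,4-benzodioxin-6-yl]prop-2-enal
Conditions: Ph3P=CHCHO (1.2 equiv), toluene/THF (3:1), 80 °C
Reagents that add atoms: (triphenylphosphoranylidene)acetaldehyde O=CC=P(c1ccccc1)(c1ccccc1)c1ccccc1
Why: Wittig olefination with a stabilised ylide should give the (E)-enal; the ylide is too weakly basic to be quenched by the phenol or the alcohol, and a small excess limits a second homologation.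

## Compound list

1 | 3-bromo-5-hydroxybenzaldehyde | O=Cc1cc(O)cc(Br)c1 | starting material
2 | 3-bromo-5-(1,3-dioxolan-2-yl)phenol | Oc1cc(Br)cc(C2OCCO2)c1 | intermediate
3 | (E)-3-(3,4,5-trimethoxyphenyl)prop-2-en-1-ol | COc1cc(/C=C/CO)cc(OC)c1OC | starting material
4 | [(2R,3R)-3-(3,4,5-trimethoxyphenyl)oxiran-2-yl]methanol | OC[C@H]1O[C@@H]1c1cc(OC)c(OC)c(OC)c1 | intermediate
5 | (2R,3S)-3-[3-bromo-5-(1,3-dioxolan-2-yl)phenoxy]-3-(3,4,5-trimethoxyphenyl)propane-1,2-diol (anti) | COc1cc([C@H](Oc2cc(Br)cc(C3OCCO3)c2)[C@H](O)CO)cc(OC)c1OC | intermediate
6 | (1S,2R)-1-[3-bromo-5-(1,3-dioxolan-2-yl)phenoxy]-3-(methoxymethoxy)-1-(3,4,5-trimethoxyphenyl)propan-2-ol (anti) | COc1cc([C@H](Oc2cc(Br)cc(C3OCCO3)c2)[C@H](O)COCOC)cc(OC)c1OC | intermediate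
7 | (1S,2S)-1-[3-bromo-5-(1,3-dioxolan-2-yl)phenoxy]-3-(methoxymethoxy)-1-(3,4,5-trimethoxyphenyl)propan-2-yl 4-nitrobenzoate | COc1cc([C@H](Oc2cc(Br)cc(C3OCCO3)c2)[C@@H](OC(=O)c2ccc(cc2)[N+](=O)[O-])COCOC)cc(OC)c1OC | intermediate
8 | (1S,2S)-1-[3-bromo-5-(1,3-dioxolan-2-yl)phenoxy]-3-(methoxymethoxy)-1-(3,4,5-trimethoxyphenyl)propan-2-ol (syn) | COc1cc([C@H](Oc2cc(C3OCCO3)cc(Br)c2)[C@@H](O)COCOC)cc(OC)c1OC | intermediate
9 | lithium alkoxide of the C8a–C8 aryne derived from 8 (not isolated) | COc1cc([C@H](OC2=CC(C3OCCO3)=CC#C2)[C@@H]([O-])COCOC)cc(OC)c1OC.[Li+] | intermediate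
10 | (2S,3S)-6-(1,3-dioxolan-2-yl)-8-lithio-2-[(methoxymethoxy)methyl]-3-(3,4,5-trimethoxyphenyl)-2,3-dihydro-1,4-benzodioxine (not isolated) | COc1cc([C@@H]2Oc3cc(C4OCCO4)cc([Li])c3O[C@H]2COCOC)cc(OC)c1OC | intermediate
11 | lithium trimethoxy[(2S,3S)-6-(1,3-dioxolan-2-yl)-2-[(methoxymethoxy)methyl]-3-(3,4,5-trimethoxyphenyl)-2,3-dihydro-1,4-benzodioxin-8-yl]borate (not isolated) | COc1cc([C@@H]2Oc3cc(C4OCCO4)cc([B-](OC)(OC)OC)c3O[C@H]2COCOC)cc(OC)c1OC.[Li+] | intermediate
12 | (2S,3S)-6-(1,3-dioxolan-2-yl)-8-hydroxy-2-[(methoxymethoxy)methyl]-3-(3,4,5-trimethoxyphenyl)-2,3-dihydro-1,4-benzodioxine | COc1cc([C@@H]2Oc3cc(C4OCCO4)cc(O)c3O[C@H]2COCOC)cc(OC)c1OC | intermediate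
13 | (2S,3S)-8-hydroxy-2-(hydroxymethyl)-3-(3,4,5-trimethoxyphenyl)-2,3-dihydro-1,4-benzodioxine-6-carbaldehyde | COc1cc([C@@H]2Oc3cc(C=O)cc(O)c3O[C@H]2CO)cc(OC)c1OC | intermediate
14 | (2E)-3-[(2S,3S)-8-hydroxy-2-(hydroxymethyl)-3-(3,4,5-trimethoxyphenyl)-2,3-dihydro-1,4-benzodioxin-6-yl]prop-2-enal | COc1cc([C@@H]2Oc3cc(/C=C/C=O)cc(O)c3O[C@H]2CO)cc(OC)c1OC | target

## Step count and least certain steps

Total step count: 9. Longest linear sequence: 8 steps (from 3 through steps 2 to 9; the branch from 1 is equally long, steps 1 and 3 to 9).

**Step 7 (key step).**
- What may go wrong: proton return from the amine to the C8 carbanion before the borate is added, which would leave C8 unoxygenated. Other risks are intermolecular capture of the aryne by the amide or by another aryllithium, lithiation at C7 followed by loss of LiBr in the wrong direction, deprotonation of the acetal C–H, and base-induced β-elimination from C3 that reopens the dioxane once the alkoxide is consumed.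
- Fallback (sets out from 6, returns at 12): the two oxygens are introduced separately and the ring is closed by substitution at C2 instead of addition to an aryne.
  - Anti alcohol 6 is lithiated at the same C–H with lithium 2,2,6,6-tetramethylpiperidide at −78 °C and quenched cold with B(OMe)3 before LiBr is lost. Oxidation with H2O2 should give (1S,2R)-1-[3-bromo-5-(1,3-dioxolan-2-yl)-2-hydroxyphenoxy]-3-(methoxymethoxy)-1-(3,4,5-trimethoxyphenyl)propan-2-ol F1.
  - An intramolecular Mitsunobu reaction (PPh3, DIAD, THF) lets the new phenol displace the activated secondary hydroxyl with inversion. This supplies the inversion that steps 5 and 6 perform in the main route, and should give (2S,3S)-8-bromo-6-(1,3-dioxolan-2-yl)-2-[(methoxymethoxy)methyl]-3-(3,4,5-trimethoxyphenyl)-2,3-dihydro-1,4-benzodioxine F2.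
  - Palladium-catalysed hydroxylation of the aryl bromide (Pd2(dba)3, 2-di-tert-butylphosphino-2',4',6'-triisopropylbiphenyl, KOH, dioxane/H2O, 100 °C) then leads to 12.

**Step 5.**
- What may go wrong: slow displacement at a carbinol carbon flanked by two oxygenated carbons, so that elimination, or participation of ring B leading to retention, competes with inversion.
- Fallback (sets out from 6, returns at 8): an oxidation and reduction pair replaces the substitution.
  - Buffered Dess–Martin oxidation (NaHCO3, CH2Cl2) gives (1S)-1-[3-bromo-5-(1,3-dioxolan-2-yl)phenoxy]-3-(methoxymethoxy)-1-(3,4,5-trimethoxyphenyl)propan-2-one F3, which is used at once because its benzylic α-carbon is enolisable.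
  - Corey–Bakshi–Shibata reduction with the (R)-configured methyl oxazaborolidine and BH3·SMe2 at −20 °C follows. By the large/small model, with the aryloxy(aryl)methyl branch as the large group, hydride should be delivered to the face that gives the (2S) carbinol, so 8 is reached directly. Reagent control is asked here to override the modest substrate preference for the anti isomer.

**Step 4.**
- What may go wrong: incomplete discrimination between the two hydroxyls, giving bis-ether and the secondary ether.
- Fallback (sets out from 4, returns at 6): the order of protection and opening is reversed.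
  - Epoxy alcohol 4 has a single hydroxyl and is converted with MOMCl and iPr2NEt into (2R,3R)-2-[(methoxymethoxy)methyl]-3-(3,4,5-trimethoxyphenyl)oxirane F4.
  - The caesium phenoxide of 2 (Cs2CO3, DMF, 80 °C) then opens F4 at the benzylic carbon with inversion to give 6. This also rules out epoxide migration (Payne rearrangement) before the opening.

**Step 9.**
- What may go wrong: a second olefination of the product enal by the ylide, and slow conversion if 13 is poorly soluble.
- Fallback (sets out from 13, returns at 14): the enal is built through the ester oxidation level.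
  - Ethyl (triphenylphosphoranylidene)acetate (toluene/THF, 80 °C), which cannot homologate its own product, gives ethyl (2E)-3-[(2S,3S)-8-hydroxy-2-(hydroxymethyl)-3-(3,4,5-trimethoxyphenyl)-2,3-dihydro-1,4-benzodioxin-6-yl]prop-2-enoate F5.
  - Excess i-Bu2AlH (CH2Cl2, −78 °C) gives (2S,3S)-2-(hydroxymethyl)-6-[(1E)-3-hydroxyprop-1-en-1-yl]-3-(3,4,5-trimethoxyphenyl)-2,3-dihydro-1,4-benzodioxin-8-ol F6.
  - MnO2 (CH2Cl2, rt) oxidises the allylic alcohol selectively in the presence of the saturated primary alcohol to give 14.

## Further compounds

F1 | step 7 | (1S,2R)-1-[3-bromo-5-(1,3-dioxolan-2-yl)-2-hydroxyphenoxy]-3-(methoxymethoxy)-1-(3,4,5-trimethoxyphenyl)propan-2-ol | COc1cc([C@H](Oc2cc(C3OCCO3)cc(Br)c2O)[C@H](O)COCOC)cc(OC)c1OC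
F2 | step 7 | (2S,3S)-8-bromo-6-(1,3-dioxolan-2-yl)-2-[(methoxymethoxy)methyl]-3-(3,4,5-trimethoxyphenyl)-2,3-dihydro-1,4-benzodioxine | COc1cc([C@@H]2Oc3cc(C4OCCO4)cc(Br)c3O[C@H]2COCOC)cc(OC)c1OC
F3 | step 5 | (1S)-1-[3-bromo-5-(1,3-dioxolan-2-yl)phenoxy]-3-(methoxymethoxy)-1-(3,4,5-trimethoxyphenyl)propan-2-one | COc1cc([C@H](Oc2cc(Br)cc(C3OCCO3)c2)C(=O)COCOC)cc(OC)c1OC
F4 | step 4 | (2R,3R)-2-[(methoxymethoxy)methyl]-3-(3,4,5-trimethoxyphenyl)oxirane | COCOC[C@H]1O[C@@H]1c1cc(OC)c(OC)c(OC)c1
F5 | step 9 | ethyl (2E)-3-[(2S,3S)-8-hydroxy-2-(hydroxymethyl)-3-(3,4,5-trimethoxyphenyl)-2,3-dihydro-1,4-benzodioxin-6-yl]prop-2-enoate | COc1cc([C@@H]2Oc3cc(/C=C/C(=O)OCC)cc(O)c3O[C@H]2CO)cc(OC)c1OC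
F6 | step 9 | (2S,3S)-2-(hydroxymethyl)-6-[(1E)-3-hydroxyprop-1-en-1-yl]-3-(3,4,5-trimethoxyphenyl)-2,3-dihydro-1,4-benzodioxin-8-ol | COc1cc([C@@H]2Oc3cc(/C=C/CO)cc(O)c3O[C@H]2CO)cc(OC)c1OC
A1 | alternative 1 | tricyclic lactone: benzodioxane methyl ester with C2 tied to the C8 oxygen through a lactone carbonyl, aryl trans to that carbonyl carbon | COc1cc([C@@H]2Oc3cc(C(=O)OC)cc4OC(=O)[C@@H]2Oc34)cc(OC)c1OC
A2 | alternative 1 | methyl 7-[(diazoacetyl)oxy]-2-(3,4,5-trimethoxyphenyl)-1,3-benzodioxole-5-carboxylate (acetal carbon not assigned) | COc1cc(C2Oc3cc(C(=O)OC)cc(OC(=O)C=[N+]=[N-])c3O2)cc(OC)c1OC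
A3 | alternative 2 | trans 2-(iodomethyl)-8-(methoxymethoxy)-3-(3,4,5-trimethoxyphenyl)-2,3-dihydro-1,4-benzodioxine-6-carbaldehyde | COc1cc([C@@H]2Oc3cc(C=O)cc(OCOC)c3O[C@H]2CI)cc(OC)c1OC
A4 | alternative 2 | 4-hydroxy-3-(methoxymethoxy)-5-{[(1R)-1-(3,4,5-trimethoxyphenyl)prop-2-en-1-yl]oxy}benzaldehyde | COc1cc([C@@H](C=C)Oc2cc(C=O)cc(OCOC)c2O)cc(OC)c1OC
A5 | alternative 3 | trans 2-[(tert-butyldimethylsilyloxy)methyl]-8-hydroxy-3-(3,4,5-trimethoxyphenyl)-2,3-dihydro-1,4-benzodioxine-6-carbaldehyde | COc1cc([C@@H]2Oc3cc(C=O)cc(O)c3O[C@H]2CO[Si](C)(C)C(C)(C)C)cc(OC)c1OC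
A6 | alternative 3 | 4-{[(2R)-1-[(tert-butyldimethylsilyl)oxy]-3-(3,4,5-trimethoxyphenyl)propan-2-yl]oxy}-3,5-dihydroxybenzaldehyde | COc1cc(C[C@H](CO[Si](C)(C)C(C)(C)C)Oc2c(O)cc(C=O)cc2O)cc(OC)c1OC
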